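**Retrosynthetic overview**
- The target is reached from its 5,7-di-O-benzyl, chroman-3-O-acetyl flavonol; the C3 hydroxyl of ring C comes from epoxidation of the C2=C3 bond of the corresponding flavone.
- Ring C is disconnected at C4–C4a. The strategy rests on ring A, a benzene ring with oxygens at C5, C7 and C8a (1,3,5-pattern): its two carbons ortho to O1 (future C4a and C8) are mirror-equivalent and strongly activated, so the acyl carbon C4 of a (Z)-3-aryloxyacrylic acid can be attached last.
- That acid holds O1–C2 and ring B already; it comes from conjugate addition of 3,5-bis(benzyloxy)phenol to an arylpropiolate, made by Sonogashira coupling of a 6-iodochroman-3-ol.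
- The dihydropyran of ring B is built first from 4-iodophenol: propargyl ether, Claisen/electrocyclization to the 2,2-dimethylchromene, Jacobsen epoxidation (sets C3 as R), hydride opening at C4.
- Order of ring formation: chroman pyran ring first, pyranone ring C last; both benzene rings are bought.

Key step: step 9

Assumption: the (R,R)-(salen)MnCl catalyst is taken to give the (3R,4R)-epoxide of a 2,2-dimethylchromene, as for the parent chromene; if the opposite sense were found, the (S,S) catalyst would be used.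

**Route**

Step 1
Reactants: 1 4-iodophenol; 2 3-chloro-3-methylbut-1-yne
Product: 3 1-iodo-4-[(2-methylbut-3-yn-2-yl)oxy]benzene
Conditions: CuCl2·2H2O (cat.), DBU, MeCN, 0 °C
Reagents that add atoms: none
Why: Copper-catalysed O-alkylation of a phenol with a tertiary propargylic chloride is the standard way to aryl 1,1-dimethylpropargyl ethers and does not touch the aryl iodide.

Step 2
Reactants: 3 1-iodo-4-[(2-methylbut-3-yn-2-yl)oxy]benzene
Product: 4 6-iodo-2,2-dimethyl-2H-chromene
Conditions: PhNEt2, 190 °C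
Reagents that add atoms: none
Why: A thermal aryl propargyl ether Claisen rearrangement, 1,5-hydrogen shift and oxa-6π-electrocyclization cascade should give the chromene, the para iodine leaving only the two equivalent ortho positions for the rearrangement.

Step 3
Reactants: 4 6-iodo-2,2-dimethyl-2H-chromene
Product: 5 (3R,4R)-3,4-epoxy-6-iodo-2,2-dimethylchroman
Conditions: (R,R)-N,N'-bis(3,5-di-tert-butylsalicylidene)-1,2-cyclohexanediaminomanganese chloride, (R,R)-(salen)MnCl (cat.), 4-phenylpyridine N-oxide (cat.), aq. NaOCl (pH 11.3), CH2Cl2, 0 °C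
Reagents that add atoms: sodium hypochlorite, [Na+].[O-]Cl
Why: Jacobsen–Katsuki epoxidation, for which cis-configured 2,2-dimethylchromenes are a privileged substrate class, should deliver oxygen to one face of the C3=C4 bond under control of the (R,R)-salen ligand and so set C3 and C4 as R.

Step 4
Reactants: 5 (3R,4R)-3,4-epoxy-6-iodo-2,2-dimethylchroman
Product: 6 (3R)-6-iodo-2,2-dimethylchroman-3-ol
Conditions: LiBHEt3, THF, 0 °C; then H2O
Reagents that add atoms: none
Why: Regioselective SN2 reduction of the epoxide, in which hydride attacks the benzylic C4 because C3 is shielded by the quaternary C2, turns C4 into CH2 and leaves the C3–O bond, its R configuration and the aryl iodide untouched.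

Step 5
Reactants: 6 (3R)-6-iodo-2,2-dimethylchroman-3-ol; 7 methyl propiolate
Product: 8 methyl 3-[(3R)-3-hydroxy-2,2-dimethylchroman-6-yl]prop-2-ynoate
Conditions: Pd(PPh3)2Cl2 (cat.), CuI (cat.), K2CO3, THF, 60 °C
Reagents that add atoms: none
Why: Sonogashira coupling of the aryl iodide with the terminal alkyne, run with an inorganic base because amines add to propiolates, should tolerate the hindered free secondary alcohol.

Step 6
Reactants: 8 methyl 3-[(3R)-3-hydroxy-2,2-dimethylchroman-6-yl]prop-2-ynoate; 9 3,5-bis(benzyloxy)phenol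
Product: 10 methyl (Z)-3-[3,5-bis(benzyloxy)phenoxy]-3-[(3R)-3-hydroxy-2,2-dimethylchroman-6-yl]prop-2-enoate
Conditions: K2CO3, DMF, 90 °C
Reagents that add atoms: none
Why: Base-mediated oxa-Michael addition of the phenoxide to the beta carbon of the arylpropiolate forms the O1–C2 bond, anti protonation placing the aryloxy group cis to the ester (Z), while the far less acidic hindered alcohol does not compete.

Step 7
Reactants: 10 methyl (Z)-3-[3,5-bis(benzyloxy)phenoxy]-3-[(3R)-3-hydroxy-2,2-dimethylchroman-6-yl]prop-2-enoate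
Product: 11 (Z)-3-[3,5-bis(benzyloxy)phenoxy]-3-[(3R)-3-hydroxy-2,2-dimethylchroman-6-yl]prop-2-enoic acid
Conditions: LiOH·H2O, THF/MeOH/H2O, 45 °C; then 1 M HCl to pH 3
Reagents that add atoms: lithium hydroxide, [Li+].[OH-]
Why: Saponification at the ester carbonyl is the long-established way to 3-aryloxyacrylic acids and leaves the benzyl ethers and the push–pull enol ether intact.

Step 8
Reactants: 11 (Z)-3-[3,5-bis(benzyloxy)phenoxy]-3-[(3R)-3-hydroxy-2,2-dimethylchroman-6-yl]prop-2-enoic acid
Product: 13 (Z)-3-[3,5-bis(benzyloxy)phenoxy]-3-[(3R)-3-acetoxy-2,2-dimethylchroman-6-yl]prop-2-enoic acid, via acetic mixed anhydride 12 (not isolated)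
Conditions: Ac2O, pyridine, DMAP (cat.), CH2Cl2, rt; then H2O/pyridine
Reagents that add atoms: acetic anhydride, CC(=O)OC(C)=O
Why: DMAP-catalysed acetylation of the secondary alcohol also turns the carboxyl group into its acetic mixed anhydride, which water cleaves at the more electrophilic acetyl carbonyl on work-up, so that only the O-acetate remains.

Step 9
Reactants: 13 (Z)-3-[3,5-bis(benzyloxy)phenoxy]-3-[(3R)-3-acetoxy-2,2-dimethylchroman-6-yl]prop-2-enoic acid
Product: 15 (3R)-6-[5,7-bis(benzyloxy)-4-oxo-4H-chromen-2-yl]-2,2-dimethylchroman-3-yl acetate, via mixed trifluoroacetic anhydride 14 (not isolated)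
Conditions: TFAA, CH2Cl2, 0 °C → rt
Reagents that add atoms: none
Why: TFAA converts the acid into the mixed trifluoroacetic anhydride, whose acyl carbon (as such or as the acylium ion) is attacked by the ring A carbon ortho to the vinyl ether oxygen; loss of a proton from the Wheland intermediate and of trifluoroacetic acid gives the pyranone with the new C4–C4a bond. The closest known reaction is the intramolecular Friedel–Crafts acylation of 3-aryloxyacrylic and 3-aryloxycinnamic acids to chromones and flavones under anhydride or strong-acid activation. Ring C closes in a 6-exo-trig mode, the arene carbon adding to the trigonal acyl carbon whose C=O stays outside the ring. No stereocenter is formed, and the acetate-bearing C3 of the chroman is remote and not ionizable under these conditions. Regioselectivity is secured by the mirror symmetry of the 3,5-bis(benzyloxy)phenoxy ring, which makes the two carbons ortho to the ether oxygen identical (each also ortho to one and para to the other benzyloxy group), while the para carbon cannot reach the acyl carbon. Only the Z acid can close, and the trifluoroacetic acid set free equilibrates the push–pull alkene by reversible protonation at the alpha carbon, so any E material should be drawn through.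

Step 10
Reactants: 15 (3R)-6-[5,7-bis(benzyloxy)-4-oxo-4H-chromen-2-yl]-2,2-dimethylchroman-3-yl acetate
Product: 17 (3R)-6-[5,7-bis(benzyloxy)-3-hydroxy-4-oxo-4H-chromen-2-yl]-2,2-dimethylchroman-3-yl acetate, via flavone 2,3-epoxide 16 (not isolated)
Conditions: DMDO (acetone solution), CH2Cl2, 0 °C → rt; then p-TsOH·H2O (cat.), CH2Cl2, rt
Reagents that add atoms: dimethyldioxirane, CC1(C)OO1
Why: Epoxidation of the C2=C3 bond by dimethyldioxirane followed by acid-catalysed opening at C2 (oxocarbenium ion) and loss of the C3 proton is the established flavone-to-flavonol conversion, and the acetate and aryl benzyl ethers are inert to the neutral oxidant.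

Step 11
Reactants: 17 (3R)-6-[5,7-bis(benzyloxy)-3-hydroxy-4-oxo-4H-chromen-2-yl]-2,2-dimethylchroman-3-yl acetate
Product: 18 5,7-bis(benzyloxy)-3-hydroxy-2-[(3R)-3-hydroxy-2,2-dimethylchroman-6-yl]-4H-chromen-4-one
Conditions: K2CO3, MeOH/THF, rt, under Ar; then aq. NH4Cl
Reagents that add atoms: none
Why: Base-catalysed transesterification with methanol removes the acetate at its acyl carbon without touching the benzyl ethers or the C3–O bond of the chroman, the exclusion of air protecting the flavonol anion.

Step 12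
Reactants: 18 5,7-bis(benzyloxy)-3-hydroxy-2-[(3R)-3-hydroxy-2,2-dimethylchroman-6-yl]-4H-chromen-4-one
Product: 19 3,5,7-trihydroxy-2-[(3R)-3-hydroxy-2,2-dimethylchroman-6-yl]-4H-chromen-4-one (target)
Conditions: H2 (1 atm), Pd/C, THF/MeOH, rt
Reagents that add atoms: none
Why: Hydrogenolysis of the two aryl benzyl ethers over palladium on carbon should spare the tetrasubstituted conjugated C2=C3 bond and the non-benzylic chroman alcohol, whose R configuration is unaffected.

**Compound list**
1 | 4-iodophenol | Oc1ccc(I)cc1 | starting material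
2 | 3-chloro-3-methylbut-1-yne | C#CC(C)(C)Cl | starting material
3 | 1-iodo-4-[(2-methylbut-3-yn-2-yl)oxy]benzene | C#CC(C)(C)Oc1ccc(I)cc1 | intermediate
4 | 6-iodo-2,2-dimethyl-2H-chromene | CC1(C)C=Cc2cc(I)ccc2O1 | intermediate
5 | (3R,4R)-3,4-epoxy-6-iodo-2,2-dimethylchroman | CC1(C)Oc2ccc(I)cc2[C@H]3O[C@@H]13 | intermediate
6 | (3R)-6-iodo-2,2-dimethylchroman-3-ol | CC1(C)Oc2ccc(I)cc2C[C@H]1O | intermediate
7 | methyl propiolate | C#CC(=O)OC | starting material
8 | methyl 3-[(3R)-3-hydroxy-2,2-dimethylchroman-6-yl]prop-2-ynoate | CC1(C)Oc2ccc(C#CC(=O)OC)cc2C[C@H]1O | intermediate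
9 | 3,5-bis(benzyloxy)phenol | Oc1cc(OCc2ccccc2)cc(OCc2ccccc2)c1 | starting material
10 | methyl (Z)-3-[3,5-bis(benzyloxy)phenoxy]-3-[(3R)-3-hydroxy-2,2-dimethylchroman-6-yl]prop-2-enoate | CC1(C)Oc2ccc(/C(Oc3cc(OCc4ccccc4)cc(OCc4ccccc4)c3)=C/C(=O)OC)cc2C[C@H]1O | intermediate
11 | (Z)-3-[3,5-bis(benzyloxy)phenoxy]-3-[(3R)-3-hydroxy-2,2-dimethylchroman-6-yl]prop-2-enoic acid | CC1(C)Oc2ccc(/C(Oc3cc(OCc4ccccc4)cc(OCc4ccccc4)c3)=C/C(=O)O)cc2C[C@H]1O | intermediate
12 | acetic (Z)-3-[3,5-bis(benzyloxy)phenoxy]-3-[(3R)-3-acetoxy-2,2-dimethylchroman-6-yl]prop-2-enoic anhydride | CC1(C)Oc2ccc(/C(Oc3cc(OCc4ccccc4)cc(OCc4ccccc4)c3)=C/C(=O)OC(C)=O)cc2C[C@H]1OC(C)=O | intermediate (not isolated)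
13 | (Z)-3-[3,5-bis(benzyloxy)phenoxy]-3-[(3R)-3-acetoxy-2,2-dimethylchroman-6-yl]prop-2-enoic acid | CC1(C)Oc2ccc(/C(Oc3cc(OCc4ccccc4)cc(OCc4ccccc4)c3)=C/C(=O)O)cc2C[C@H]1OC(C)=O | intermediate
14 | (Z)-3-[3,5-bis(benzyloxy)phenoxy]-3-[(3R)-3-acetoxy-2,2-dimethylchroman-6-yl]prop-2-enoic trifluoroacetic anhydride | CC1(C)Oc2ccc(/C(Oc3cc(OCc4ccccc4)cc(OCc4ccccc4)c3)=C/C(=O)OC(=O)C(F)(F)F)cc2C[C@H]1OC(C)=O | intermediate (not isolated)
15 | (3R)-6-[5,7-bis(benzyloxy)-4-oxo-4H-chromen-2-yl]-2,2-dimethylchroman-3-yl acetate | CC1(C)Oc2ccc(-c3cc(=O)c4c(OCc5ccccc5)cc(OCc5ccccc5)cc4o3)cc2C[C@H]1OC(C)=O | intermediate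
16 | 2,3-epoxide of 15 (cis-fused oxirane, both diastereomers relative to the chroman center) | CC1(C)Oc2ccc(C34OC3C(=O)c3c(OCc5ccccc5)cc(OCc5ccccc5)cc3O4)cc2C[C@H]1OC(C)=O | intermediate (not isolated)
17 | (3R)-6-[5,7-bis(benzyloxy)-3-hydroxy-4-oxo-4H-chromen-2-yl]-2,2-dimethylchroman-3-yl acetate | CC1(C)Oc2ccc(-c3oc4cc(OCc5ccccc5)cc(OCc5ccccc5)c4c(=O)c3O)cc2C[C@H]1OC(C)=O | intermediate
18 | 5,7-bis(benzyloxy)-3-hydroxy-2-[(3R)-3-hydroxy-2,2-dimethylchroman-6-yl]-4H-chromen-4-one | CC1(C)Oc2ccc(-c3oc4cc(OCc5ccccc5)cc(OCc5ccccc5)c4c(=O)c3O)cc2C[C@H]1O | intermediate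
19 | 3,5,7-trihydroxy-2-[(3R)-3-hydroxy-2,2-dimethylchroman-6-yl]-4H-chromen-4-one | CC1(C)Oc2ccc(-c3oc4cc(O)cc(O)c4c(=O)c3O)cc2C[C@H]1O | target

**Step count**
Total steps: 12. Longest linear sequence: 12 steps (1 to 19).

**Steps most likely to fail**

Step 9. The closure may be overtaken by intermolecular C-trifluoroacetylation of the very electron-rich ring A, by acid-induced loss of the benzyl ether that ends up peri to the new carbonyl, or by failure of E acid to isomerize to the cyclizing Z form. The fallback builds ring C by the chalcone route instead, setting out from 6 and returning at 15. Iodine–lithium exchange on 6 (n-BuLi, 2.2 equiv, THF, −78 °C) and a DMF quench should give (3R)-3-hydroxy-2,2-dimethylchroman-6-carbaldehyde F1. Claisen–Schmidt condensation of F1 with purchased 1-[2,4-bis(benzyloxy)-6-hydroxyphenyl]ethanone (CC(=O)c1c(O)cc(OCc2ccccc2)cc1OCc1ccccc1; KOH, EtOH, rt) should give (E)-1-[2,4-bis(benzyloxy)-6-hydroxyphenyl]-3-[(3R)-3-hydroxy-2,2-dimethylchroman-6-yl]prop-2-en-1-one F2. Oxidative cyclization (I2 cat., DMSO, 120 °C) should give 5,7-bis(benzyloxy)-2-[(3R)-3-hydroxy-2,2-dimethylchroman-6-yl]-4H-chromen-4-one F3, and acetylation (Ac2O, pyridine, DMAP) returns to 15.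

Step 6. The electron-rich aryl group on the alkyne lowers its electrophilicity, so phenoxide addition may be sluggish and forcing conditions may erode the alkene geometry or let the alkoxide compete. The fallback replaces the conjugate addition by a copper-catalysed C–O coupling, setting out from 8 and returning at 10. Hydroiodination of 8 (NaI, AcOH, 70 °C) should give methyl (Z)-3-iodo-3-[(3R)-3-hydroxy-2,2-dimethylchroman-6-yl]prop-2-enoate F4. Ullmann-type vinylation of phenol 9 with F4 (CuI cat., N,N-dimethylglycine, Cs2CO3, dioxane, 90 °C) should proceed with retention of geometry to give 10.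

Step 10. Epoxidation of the conjugated C2=C3 bond may be slow enough for dimethyldioxirane to oxidize the benzylic C4–H bonds of the chroman or the benzyl ether methylenes, and the epoxide may not rearrange cleanly to the enol. The fallback is a hypervalent-iodine oxidation, setting out from 15 and returning at 18. PhI(OAc)2 with KOH in MeOH (0 °C → rt) should add methoxide at C2, hydroxylate C3 and cleave the acetate, giving 5,7-bis(benzyloxy)-2-[(3R)-3-hydroxy-2,2-dimethylchroman-6-yl]-2,4,4-trimethoxychroman-3-ol F5 (2,3-cis, both diastereomers relative to the chroman center). Aqueous HCl in acetone should then hydrolyse the acetal and eliminate methanol to give 18.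

**Further compounds**
F1 | step 9 | (3R)-3-hydroxy-2,2-dimethylchroman-6-carbaldehyde | CC1(C)Oc2ccc(C=O)cc2C[C@H]1O
F2 | step 9 | (E)-1-[2,4-bis(benzyloxy)-6-hydroxyphenyl]-3-[(3R)-3-hydroxy-2,2-dimethylchroman-6-yl]prop-2-en-1-one | CC1(C)Oc2ccc(/C=C/C(=O)c3c(O)cc(OCc4ccccc4)cc3OCc3ccccc3)cc2C[C@H]1O
F3 | step 9 | 5,7-bis(benzyloxy)-2-[(3R)-3-hydroxy-2,2-dimethylchroman-6-yl]-4H-chromen-4-one | CC1(C)Oc2ccc(-c3cc(=O)c4c(OCc5ccccc5)cc(OCc5ccccc5)cc4o3)cc2C[C@H]1O
F4 | step 6 | methyl (Z)-3-iodo-3-[(3R)-3-hydroxy-2,2-dimethylchroman-6-yl]prop-2-enoate | CC1(C)Oc2ccc(/C(I)=C/C(=O)OC)cc2C[C@H]1O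
F5 | step 10 | 5,7-bis(benzyloxy)-2-[(3R)-3-hydroxy-2,2-dimethylchroman-6-yl]-2,4,4-trimethoxychroman-3-ol | CC1(C)Oc2ccc(C3(OC)Oc4cc(OCc5ccccc5)cc(OCc5ccccc5)c4C(OC)(OC)C3O)cc2C[C@H]1O
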